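## The problem

The target 17 consists of two hexasubstituted benzene rings joined by one methylene. Ring A is a 5′-methyl-3′-isobutyrylphloroglucinol (bridge at C1′, hydroxyls at C2′, C4′ and C6′). Ring B is a C6-methylated phloroglucinol whose C8a oxygen and C4a carbon are tied into the 2,2-dimethyl-dihydropyranone ring C, with the bridge at C8. There is no stereocentre, so the difficulty is regiochemical: positions that differ only in their neighbours (C6 versus C8, O1 versus the C5 oxygen, the three carbon substituents of ring A) must be told apart. Condensing two free phloroglucinols with formaldehyde gives mixtures of homo- and hetero-dimers, so the rings must meet as one nucleophile and one electrophile. The finished polyphenol is fragile: phloroglucinolates oxidise in air, strong acid can cut or exchange the diarylmethane bridge, and ring C can open by retro-oxa-Michael and, with a free C5 hydroxyl, reclose to the 8-methyl isomer. The C3 methylene of the chromanone is enolisable, so strong amide bases are excluded once ring C is present. The enabling feature is that ring A carries oxygen on every second carbon plus one acyl group, so it is a folded tetraketide with an isobutyryl starter. If its C2′–C3′ bond is left open, the chain closes instead to a 4-hydroxy-2-pyranone (C2′ = lactone carbonyl, C1′ = pyranone C3, C6′ = C4, C5′ = C5, C4′ = C6, C3′ = side-chain methylene). Pyranone C3 is the only nucleophilic ring carbon and can take the bridge carbon exactly once.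

## Retrosynthesis

**17 from 16.** The two O–CH3 bonds at C5 and C7 of ring B are cut. Methyl is chosen because ring C is made in a strongly acidic medium that other phenol protecting groups would not survive. A capped C5 oxygen also makes reclosure of ring C on the wrong oxygen impossible under base, and a capped C7 oxygen keeps the neighbouring aldehyde from lactone-exchange side reactions. The forward step must cleave two aryl methyl ethers without touching the bridge or ring C.

**16 from 14 (through 15).** The C2′–C3′ bond of ring A is cut, which turns the arene into pyranone 14. The alternative of bridging a finished acylphloroglucinol reintroduces the cross-coupling problem, whereas 14 already holds the bridge and all six ring-A substituents in latent form. The forward reaction must open the lactone with methoxide to triketo ester 15 and close it by Claisen, not aldol, condensation.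

**14 from 5 and 12 (through 13).** The bond between pyranone C3 and the bridging carbon is cut, giving pyranone 5 as the only carbon acid and aldehyde 12 as the only electrophile. Benzyl halide alkylation is rejected because 4-hydroxypyranones partition between O- and C-alkylation. The side chain is installed before this union, because acylating the 6-methyl group afterwards would require an amide base in the presence of the enolisable chromanone. The forward step is a Knoevenagel condensation to alkylidene 13 with in situ conjugate reduction.

**5 from 3 and 4.** The bond between the side-chain methylene and the isobutyryl carbonyl is cut. Dimethylpyranone 3 is deprotonated at its 6-methyl group and acylated by Weinreb amide 4. The amide is preferred over the methyl ester because the ester is enolisable and releases the acidic product in the flask, where it quenches dianion.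

**3 from 2 from 1.** The lactone C–O bond and then the C–CO2H bond are cut, leading to 3-methylpentane-2,4-dione 1. Its dianion is carboxylated at the terminal carbon to give diketo acid 2, which is lactonised to 3. Both events are simple, and the C5 methyl of 3 (the future C5′ methyl) comes with the diketone.

**12 from 11.** The C8–CHO bond is cut. Chromanone 11 has a single free ring position, activated by three oxygens, so electrophilic formylation needs no regiocontrol.

**11 from 8 and 9 (through 10).** The C4a–C4 and O1–C2 bonds of ring C are cut. Phenol 8 is symmetric with a blocked para position, so acylation by acid 9 at either ortho carbon gives the same enone 10. Closure on the lone hydroxyl then fixes methyl at C6 and hydrogen at C8 without a regiochemical choice.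

**8 from 6 (through 7).** The C–O bond para to the methyl group is cut. 2,6-Dimethoxytoluene 6 has one C–H without an ortho neighbour, so sterically controlled borylation to 7 and oxidation install the oxygen there.

## Roads not taken

**Alternative 1:** Ring B is cut into a four-carbon and a two-carbon piece (C8a–C8, C7–C6 and C8a–C4a). Heating cyclobutenone A1 with ring-A siloxyalkyne A2 would pass through vinylketene formation, cycloaddition, ring opening and electrocyclisation to give phenol A3.
- Merits: the route is convergent, and the ring-B pattern is dictated by mechanism, not by substituent effects.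
- Weak points: ring A must first be made fully substituted and permethylated by classical means, so the harder ring gains nothing. The propargylic methylene of A2 lies between an arene and an electron-rich alkyne and can isomerise on heating. A3 still lacks ring C, and five ethers of three kinds must be removed at the end.
- Comparison: the chosen plan obtains the ring-B pattern from the symmetry of 8 and forms ring A in one ring transformation, leaving two ethers to cleave. The benzannulation is better only in not depending on a symmetric phenol, which is no constraint for this target.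

**Alternative 2:** Ring C is cut at C8a–O1, C4a–C4 and O1–C2. Fluoride (CsF) would release the C4a–C8a aryne from silyl triflate A4, and acid 9 would add through oxygen, transfer its acyl group to C4a and close ring C to give the penta-O-methyl target A5.
- Merits: ring C forms in one neutral step, and the methoxy group next to the aryne steers the carboxylate to C8a. Because no strong acid is used, acid-labile phenol protection would be possible, which is a real advantage over the chosen plan.
- Weak points: A4 is a hexasubstituted arene already carrying ring A and needs a long preparation. The attacked aryne carbon is flanked by the bulky diarylmethyl group. O-arylation without acyl transfer competes. Five methyl ethers, three of them on ring A, must be cleaved at the end.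
- Comparison: this road spends its key step on ring C, which the chosen plan makes in one step from 8 and 9. Against the protecting-group freedom of the aryne route, the chosen plan sets a two-ether deprotection and a benzyl-ether fallback.

**Alternative 3:** The C4′–O and C5–O bonds are cut. Pd(OAc)2 with K2S2O8 in CF3CO2H/(CF3CO)2O would palladate the C–H ortho to each ketone of dideoxy triacetate A6 and oxidise both positions, giving A7 after work-up.
- Merits: the intermediates are resorcinol-type rings that are less prone to air oxidation. The two ketones of the target act as directing groups, and acetates come off far more gently than methyl ethers, so the end game is better than in the chosen plan.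
- Weak points: both C–H bonds sit between the directing ketone and a methyl group, the most hindered case for cyclopalladation. The ring-A ketone is twisted by its acetoxy neighbour. Persulfate in hot acid threatens the doubly benzylic bridge (oxidation or cleavage) and scrambles acetates. Two such events must succeed on one molecule, and A6 still has to be assembled from two penta-substituted rings without phloroglucinol reactivity.
- Comparison: the chosen plan needs no oxidation, since every oxygen arrives as a carbonyl or ether of a building block. It sets this against the milder final deprotection of Alternative 3.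

Key step: step 8

Remark: 17 has no stereocentre; the stereocentres of 2 and 15 and the double-bond geometry of 13 are labile and uncontrolled, so these compounds are written without descriptors.

## Route

Step 1
Reactants: 1 3-methylpentane-2,4-dione
Product: 2 4-methyl-3,5-dioxohexanoic acid
Conditions: LiN(iPr)2 (2.2 equiv), THF, −78 to 0 °C; CO2 (g), −78 °C; cold 2 M HCl
Reagents that add atoms: carbon dioxide, O=C=O
Why: Two equivalents of amide base form the 1,3-dianion, and the terminal carbanion, formed last and most basic, captures CO2 (dianion carboxylation of a β-diketone); the diketo acid decarboxylates on standing and is carried on at once.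

Step 2
Reactants: 2 4-methyl-3,5-dioxohexanoic acid
Product: 3 4-hydroxy-5,6-dimethyl-2H-pyran-2-one
Conditions: (CF3CO)2O, CF3CO2H, 0 °C to rt; H2O
Reagents that add atoms: none
Why: Mixed-anhydride activation lets the C5 enol oxygen acylate intramolecularly (dehydrative enol-lactonisation of a 3,5-dioxo acid), and enolisation of the remaining ketone gives the stable 4-hydroxy-2-pyranone; any O-trifluoroacetate is lost on aqueous work-up.

Step 3
Reactants: 3 4-hydroxy-5,6-dimethyl-2H-pyran-2-one; 4 N-methoxy-N,2-dimethylpropanamide (N-methoxy-N-methylisobutyramide)
Product: 5 4-hydroxy-5-methyl-6-(3-methyl-2-oxobutyl)-2H-pyran-2-one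
Conditions: LiN(iPr)2 (2.1 equiv), THF, −78 °C; 4, −78 to 0 °C; aq. HCl
Reagents that add atoms: none
Why: The 4-oxide/6-methylene dianion of a 4-hydroxy-6-methylpyranone reacts with acyl donors at the exocyclic carbon, while the C5 methyl is not vinylogous to the carbonyl and stays untouched; the Weinreb amide holds the adduct as a lithium chelate until work-up, so the acidic product cannot quench the dianion or be acylated twice.

Step 4
Reactants: 6 1,3-dimethoxy-2-methylbenzene (2,6-dimethoxytoluene)
Product: 8 3,5-dimethoxy-4-methylphenol, via aryl pinacol boronate 7 (not isolated)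
Conditions: [Ir(OMe)(cod)]2 (1.5 mol %), 4,4′-di-tert-butyl-2,2′-bipyridine (3 mol %), B2pin2 (0.7 equiv), THF, 80 °C; then KHSO5 (Oxone), acetone–H2O, rt
Reagents that add atoms: bis(pinacolato)diboron, CC1(C)OB(OC1(C)C)B1OC(C)(C)C(C)(C)O1 (boryl group of 7); potassium peroxymonosulfate, [K+].[O-]S(=O)(=O)OO (phenol oxygen of 8)
Why: Iridium-catalysed C–H borylation is sterically controlled and goes to the only C–H without an ortho substituent, para to the methyl group; peroxymonosulfate then oxidises the aryl boronate to the phenol in the same flask (one-pot borylation/oxidation).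

Step 5
Reactants: 8 3,5-dimethoxy-4-methylphenol; 9 3-methylbut-2-enoic acid
Product: 11 5,7-dimethoxy-2,2,6-trimethylchroman-4-one, via hydroxyaryl enone 10 (not isolated)
Conditions: P2O5 in MeSO3H (Eaton's reagent), 70 °C
Reagents that add atoms: none
Why: Friedel–Crafts acylation at either of the two equivalent ortho positions (para is blocked by methyl) gives enone 10, which closes by 6-endo-trig oxa-Michael addition of the single phenol; the symmetry of 8 makes the ring-B pattern unambiguous and methyl ethers tolerate the medium.

Step 6
Reactants: 11 5,7-dimethoxy-2,2,6-trimethylchroman-4-one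
Product: 12 5,7-dimethoxy-2,2,6-trimethyl-4-oxochroman-8-carbaldehyde
Conditions: Cl2CHOMe, TiCl4, CH2Cl2, −10 to 0 °C; ice–water
Reagents that add atoms: dichloromethyl methyl ether, COC(Cl)Cl (formyl carbon); water, O (aldehyde oxygen on hydrolytic work-up)
Why: Rieche formylation: C8 is the only free ring position, ortho or para to all three oxygen donors and meta to the deactivating carbonyl; low temperature should spare the C5 ether peri to the ketone.

Step 7
Reactants: 5 4-hydroxy-5-methyl-6-(3-methyl-2-oxobutyl)-2H-pyran-2-one; 12 5,7-dimethoxy-2,2,6-trimethyl-4-oxochroman-8-carbaldehyde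
Product: 14 3-[(5,7-dimethoxy-2,2,6-trimethyl-4-oxochroman-8-yl)methyl]-4-hydroxy-5-methyl-6-(3-methyl-2-oxobutyl)-2H-pyran-2-one, via alkylidene pyrandione 13 (not isolated)
Conditions: Hantzsch ester (diethyl 2,6-dimethyl-1,4-dihydropyridine-3,5-dicarboxylate, 1.1 equiv), L-proline (20 mol %), CH2Cl2, rt to 40 °C
Reagents that add atoms: none
Why: Amine-catalysed Knoevenagel condensation at pyranone C3, by far the most acidic carbon of 5, gives the electron-poor alkylidene 13, which is reduced at once by conjugate hydride transfer from the dihydropyridine (three-component reductive alkylation of a cyclic 1,3-dicarbonyl); fast reduction keeps a second pyranone from adding to 13, and neither ketone is touched.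

Step 8
Reactants: 14 3-[(5,7-dimethoxy-2,2,6-trimethyl-4-oxochroman-8-yl)methyl]-4-hydroxy-5-methyl-6-(3-methyl-2-oxobutyl)-2H-pyran-2-one
Product: 16 8-[[2,4,6-trihydroxy-3-methyl-5-(2-methylpropanoyl)phenyl]methyl]-5,7-dimethoxy-2,2,6-trimethylchroman-4-one, via open-chain triketo ester 15 (not isolated)
Conditions: Mg(OMe)2 (8 equiv), MeOH, reflux, Ar; cold 1 M HCl
Reagents that add atoms: magnesium methoxide, CO[Mg]OC (supplies the ester methoxy of 15; no reagent atom remains in 16)
Why: Methoxide adds to the lactone carbonyl and opens the pyranone to the methyl 3,5,7-trioxo ester 15, which divalent magnesium holds folded as a chelated polyenolate. The most acidic carbon, the C6 methylene between the C5 and C7 carbonyls, attacks the ester carbon, expels methoxide and forms the C2′–C3′ bond; enolisation of the resulting cyclohexanetrione gives aromatic ring A with all six substituents in place. The closest known reaction is the Mg(OMe)2-mediated Claisen cyclisation of 6-(2-oxoalkyl)-4-hydroxy-2-pyranones and their triketo esters to acylphloroglucinols. The ring closes in 6-exo-trig mode, an enolate carbon adding to an exocyclic ester carbonyl. No stereocentre is formed, and the two labile centres of 15 vanish on aromatisation. The step needs Claisen to beat aldol closure: aldol attack of C2 on the C7 ketone would make the benzylated carbon quaternary, and attack of the isopropyl methine on C3 would create a gem-dimethyl carbon, so neither adduct can aromatise and both revert, leaving the phloroglucinolate as the only sink. Ring C can open only reversibly and must reclose on O1 because the C5 oxygen is capped as its methyl ether; argon protects the phloroglucinolate from air.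

Step 9
Reactants: 16 8-[[2,4,6-trihydroxy-3-methyl-5-(2-methylpropanoyl)phenyl]methyl]-5,7-dimethoxy-2,2,6-trimethylchroman-4-one
Product: 17 8-[[2,4,6-trihydroxy-3-methyl-5-(2-methylpropanoyl)phenyl]methyl]-5,7-dihydroxy-2,2,6-trimethylchroman-4-one
Conditions: BBr3 (8 equiv), CH2Cl2, −78 to 0 °C; MeOH, then H2O
Reagents that add atoms: none
Why: Lewis-acid cleavage of aryl methyl ethers: the C5 ether is peri to the ketone and cleaves through a boron chelate, and the C7 ether is twisted out of conjugation by two ortho substituents and is also labile; the ring-A phenols are borylated only transiently and return on hydrolysis, and low temperature is used to spare the bridge and ring C.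

## Compound list

1 | 3-methylpentane-2,4-dione | CC(=O)C(C)C(C)=O | starting material
2 | 4-methyl-3,5-dioxohexanoic acid | CC(=O)C(C)C(=O)CC(=O)O | intermediate
3 | 4-hydroxy-5,6-dimethyl-2H-pyran-2-one | CC1=C(C)C(O)=CC(=O)O1 | intermediate
4 | N-methoxy-N,2-dimethylpropanamide | CC(C)C(=O)N(C)OC | starting material
5 | 4-hydroxy-5-methyl-6-(3-methyl-2-oxobutyl)-2H-pyran-2-one | CC(C)C(=O)CC1=C(C)C(O)=CC(=O)O1 | intermediate
6 | 1,3-dimethoxy-2-methylbenzene (2,6-dimethoxytoluene) | COc1cccc(OC)c1C | starting material
7 | 2-(3,5-dimethoxy-4-methylphenyl)-4,4,5,5-tetramethyl-1,3,2-dioxaborolane | COc1cc(B2OC(C)(C)C(C)(C)O2)cc(OC)c1C | intermediate (not isolated)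
8 | 3,5-dimethoxy-4-methylphenol | COc1cc(O)cc(OC)c1C | intermediate
9 | 3-methylbut-2-enoic acid | CC(C)=CC(=O)O | starting material
10 | 1-(6-hydroxy-2,4-dimethoxy-3-methylphenyl)-3-methylbut-2-en-1-one | COc1cc(O)c(C(=O)C=C(C)C)c(OC)c1C | intermediate (not isolated)
11 | 5,7-dimethoxy-2,2,6-trimethylchroman-4-one | COc1cc2OC(C)(C)CC(=O)c2c(OC)c1C | intermediate
12 | 5,7-dimethoxy-2,2,6-trimethyl-4-oxochroman-8-carbaldehyde | COc1c(C=O)c2OC(C)(C)CC(=O)c2c(OC)c1C | intermediate
13 | 3-[(5,7-dimethoxy-2,2,6-trimethyl-4-oxochroman-8-yl)methylidene]-5-methyl-6-(3-methyl-2-oxobutyl)pyran-2,4-dione (geometry undefined) | CC(C)C(=O)CC1=C(C)C(=O)C(=Cc2c(OC)c(C)c(OC)c3c2OC(C)(C)CC3=O)C(=O)O1 | intermediate (not isolated)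
14 | 3-[(5,7-dimethoxy-2,2,6-trimethyl-4-oxochroman-8-yl)methyl]-4-hydroxy-5-methyl-6-(3-methyl-2-oxobutyl)-2H-pyran-2-one | CC(C)C(=O)CC1=C(C)C(O)=C(Cc2c(OC)c(C)c(OC)c3c2OC(C)(C)CC3=O)C(=O)O1 | intermediate
15 | methyl 2-[(5,7-dimethoxy-2,2,6-trimethyl-4-oxochroman-8-yl)methyl]-4,8-dimethyl-3,5,7-trioxononanoate (keto form of the magnesium polyenolate; stereoisomer mixture) | COC(=O)C(Cc1c(OC)c(C)c(OC)c2c1OC(C)(C)CC2=O)C(=O)C(C)C(=O)CC(=O)C(C)C | intermediate (not isolated)
16 | 8-[[2,4,6-trihydroxy-3-methyl-5-(2-methylpropanoyl)phenyl]methyl]-5,7-dimethoxy-2,2,6-trimethylchroman-4-one | Cc1c(O)c(Cc2c(OC)c(C)c(OC)c3c2OC(C)(C)CC3=O)c(O)c(C(=O)C(C)C)c1O | intermediate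
17 | 8-[[2,4,6-trihydroxy-3-methyl-5-(2-methylpropanoyl)phenyl]methyl]-5,7-dihydroxy-2,2,6-trimethylchroman-4-one | Cc1c(O)c(Cc2c(O)c(C)c(O)c3c2OC(C)(C)CC3=O)c(O)c(C(=O)C(C)C)c1O | target

## Step count and risks

Total: 9 steps. Longest linear sequence: 6 steps (steps 1, 2, 3, 7, 8, 9; the ring-B arm, steps 4, 5, 6, 7, 8, 9, is equally long).

The least certain steps, in route order:

**Step 3.** The dianion may act as a base instead of a carbon nucleophile (proton transfer from the amide α-carbon, incomplete second deprotonation), or acylation may occur on the 4-oxide. The fallback sets out from 3 and returns at 5. The same dianion is trapped with 2-methylpropanal, a fast addition whose alkoxide product cannot quench the dianion, to give racemic 4-hydroxy-6-(2-hydroxy-3-methylbutyl)-5-methyl-2H-pyran-2-one F1. The secondary alcohol is then oxidised to 5 with CrO3/aqueous H2SO4 in acetone (Jones oxidation). Hypervalent iodine oxidants are avoided because they attack pyranone C3.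

**Step 7.** Condensation of the doubly ortho-substituted, electron-rich aldehyde may be slow, so that proline condenses with the side-chain ketone of 5 or the dihydropyridine is consumed unproductively. The fallback sets out from 12 and returns at 14. NaBH4 in MeOH at −40 °C reduces the aldehyde in preference to the hindered, deactivated chromanone carbonyl and gives 8-(hydroxymethyl)-5,7-dimethoxy-2,2,6-trimethylchroman-4-one F2. With catalytic TsOH (or in (CF3)2CHOH) F2 ionises to a benzylic cation stabilised by two ortho and one para oxygen, and the C3 enol of 5 captures it (dehydrative Friedel–Crafts-type benzylation of a cyclic 1,3-dicarbonyl).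

**Step 8 (key step).** Methanolysis of the lactone may be too slow, because the 3-benzyl group shields the carbonyl and the oxido-pyranone is a poor electrophile. Forcing conditions could then favour non-aromatising closures or loss of water to a 4-pyranone, and the product anion can oxidise in air. The fallback sets out from 5 and returns at 16, forming ring A before the bridge. The same Mg(OMe)2 treatment is applied to the unhindered pyranone 5, the closest match to the known reaction, giving 1-(2,4,6-trihydroxy-3-methylphenyl)-2-methylpropan-1-one F3. Acid-catalysed Friedel–Crafts benzylation of F3 with 8-(hydroxymethyl)-5,7-dimethoxy-2,2,6-trimethylchroman-4-one F2 (from 12, as under step 7) then gives 16. The coupling stays directional because F2 has no free ring position and F3 has exactly one.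

**Step 9.** Hydrogen bromide and the Lewis acid may cut or exchange the diarylmethane bridge, open the tertiary alkyl aryl ether of ring C with reclosure on the newly freed C5 oxygen, or leave the C7 ether partly intact. The fallback sets out from 12 and returns at 17, moving the demethylation to a simple stage and ending with a neutral deprotection.
- BBr3 converts 12 into 5,7-dihydroxy-2,2,6-trimethyl-4-oxochroman-8-carbaldehyde F4.
- Benzyl bromide and K2CO3 in DMF give 5,7-bis(benzyloxy)-2,2,6-trimethyl-4-oxochroman-8-carbaldehyde F5.
- Reductive alkylation of 5 as in step 7 gives 3-[[5,7-bis(benzyloxy)-2,2,6-trimethyl-4-oxochroman-8-yl]methyl]-4-hydroxy-5-methyl-6-(3-methyl-2-oxobutyl)-2H-pyran-2-one F6.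
- Mg(OMe)2 as in step 8 gives 8-[[2,4,6-trihydroxy-3-methyl-5-(2-methylpropanoyl)phenyl]methyl]-5,7-bis(benzyloxy)-2,2,6-trimethylchroman-4-one F7.
- Hydrogenolysis (H2, Pd on carbon, ethyl acetate) releases 17.

## Further compounds

F1 | step 3 | 4-hydroxy-6-(2-hydroxy-3-methylbutyl)-5-methyl-2H-pyran-2-one (racemic) | CC(C)C(O)CC1=C(C)C(O)=CC(=O)O1
F2 | step 7 | 8-(hydroxymethyl)-5,7-dimethoxy-2,2,6-trimethylchroman-4-one | COc1c(CO)c2OC(C)(C)CC(=O)c2c(OC)c1C
F3 | step 8 | 1-(2,4,6-trihydroxy-3-methylphenyl)-2-methylpropan-1-one | Cc1c(O)cc(O)c(C(=O)C(C)C)c1O
F4 | step 9 | 5,7-dihydroxy-2,2,6-trimethyl-4-oxochroman-8-carbaldehyde | Cc1c(O)c(C=O)c2OC(C)(C)CC(=O)c2c1O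
F5 | step 9 | 5,7-bis(benzyloxy)-2,2,6-trimethyl-4-oxochroman-8-carbaldehyde | Cc1c(OCc2ccccc2)c(C=O)c2OC(C)(C)CC(=O)c2c1OCc1ccccc1
F6 | step 9 | 3-[[5,7-bis(benzyloxy)-2,2,6-trimethyl-4-oxochroman-8-yl]methyl]-4-hydroxy-5-methyl-6-(3-methyl-2-oxobutyl)-2H-pyran-2-one | CC(C)C(=O)CC1=C(C)C(O)=C(Cc2c(OCc3ccccc3)c(C)c(OCc3ccccc3)c3c2OC(C)(C)CC3=O)C(=O)O1
F7 | step 9 | 8-[[2,4,6-trihydroxy-3-methyl-5-(2-methylpropanoyl)phenyl]methyl]-5,7-bis(benzyloxy)-2,2,6-trimethylchroman-4-one | Cc1c(O)c(Cc2c(OCc3ccccc3)c(C)c(OCc3ccccc3)c3c2OC(C)(C)CC3=O)c(O)c(C(=O)C(C)C)c1O
A1 | alternative 1 | 3-ethoxy-2-methylcyclobut-2-en-1-one | CCOC1=C(C)C(=O)C1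
A2 | alternative 1 | 2-methyl-1-[2,4,6-trimethoxy-3-methyl-5-[3-[tri(propan-2-yl)silyloxy]prop-2-yn-1-yl]phenyl]propan-1-one | COc1c(C)c(OC)c(CC#CO[Si](C(C)C)(C(C)C)C(C)C)c(OC)c1C(=O)C(C)C
A3 | alternative 1 | 1-[3-[[4-ethoxy-6-hydroxy-3-methyl-2-[tri(propan-2-yl)silyloxy]phenyl]methyl]-2,4,6-trimethoxy-5-methylphenyl]-2-methylpropan-1-one | COc1c(C)c(OC)c(Cc2c(O)cc(OCC)c(C)c2O[Si](C(C)C)(C(C)C)C(C)C)c(OC)c1C(=O)C(C)C
A4 | alternative 2 | 3,5-dimethoxy-4-methyl-2-[[2,4,6-trimethoxy-3-methyl-5-(2-methylpropanoyl)phenyl]methyl]-6-(trimethylsilyl)phenyl trifluoromethanesulfonate | COc1c(C)c(OC)c(Cc2c(OC)c(C)c(OC)c([Si](C)(C)C)c2OS(=O)(=O)C(F)(F)F)c(OC)c1C(=O)C(C)C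
A5 | alternative 2 | 8-[[2,4,6-trimethoxy-3-methyl-5-(2-methylpropanoyl)phenyl]methyl]-5,7-dimethoxy-2,2,6-trimethylchroman-4-one | COc1c(C)c(OC)c(Cc2c(OC)c(C)c(OC)c3c2OC(C)(C)CC3=O)c(OC)c1C(=O)C(C)C
A6 | alternative 3 | 8-[[2,6-diacetoxy-3-methyl-5-(2-methylpropanoyl)phenyl]methyl]-7-acetoxy-2,2,6-trimethylchroman-4-one | Cc1cc(C(=O)C(C)C)c(OC(C)=O)c(Cc2c(OC(C)=O)c(C)cc3c2OC(C)(C)CC3=O)c1OC(C)=O
A7 | alternative 3 | 8-[[2,6-diacetoxy-4-hydroxy-3-methyl-5-(2-methylpropanoyl)phenyl]methyl]-7-acetoxy-5-hydroxy-2,2,6-trimethylchroman-4-one | Cc1c(O)c(C(=O)C(C)C)c(OC(C)=O)c(Cc2c(OC(C)=O)c(C)c(O)c3c2OC(C)(C)CC3=O)c1OC(C)=O
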